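**Strategy.** Ring B (C5–C6–C7–C8–C9–C10, drimane numbering) is a cyclohexene whose C7=C8 bond marks a Diels–Alder retron. The key step forms C5–C6 and C9–C10 in one cycloaddition between a 1,2-disubstituted butadiene and an acyclic (E)-trisubstituted enal that already carries all six ring A carbons; its E geometry becomes the trans C5-H/C10-CH3 ring fusion, which a ring A cycloalkene could not deliver, and a chiral oxazaborolidinium catalyst sets the absolute configuration. The activating formyl group then closes ring A by aldol condensation. C9 is reset through an exocyclic diene (sulfoxide elimination, hydroboration) and umbelliferone is attached last.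

Key step: step 5

Remark on numbering: drimane locants are used for the bicyclic compounds (ring A = C1–C2–C3–C4–C5–C10, ring B = C5–C10; C11 on C9, C12 on C8, C13/C14 on C4, C15 on C10); stereodescriptors are CIP.

Assumption: the sense of induction in step 5 follows the formyl C–H···O binding model of protonated oxazaborolidines, by which the (R)-catalyst should leave the α-Si face of enal 4 open; should the opposite sense apply, the (S)-catalyst is used with no other change.

Step 1
Reactants: 1 4-hydroxy-3,3-dimethylbutan-2-one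
Product: 2 2,2-dimethyl-3-oxobutanal
Conditions: Dess–Martin periodinane, NaHCO3, CH2Cl2, 0 → 23 °C
Reagents that add atoms: none
Why: Dess–Martin oxidation of a primary neopentyl alcohol; the quaternary carbon between the two carbonyls prevents enolisation, so the β-keto aldehyde should be stable.

Step 2
Reactants: 2 2,2-dimethyl-3-oxobutanal; 3 2-(triphenyl-λ5-phosphanylidene)propanal
Product: 4 (2E)-2,4,4-trimethyl-5-oxohex-2-enal
Conditions: toluene, 100 °C
Reagents that add atoms: none
Why: Wittig olefination with a formyl-stabilised ylide, which reacts only with the aldehyde and should give the (E)-enal (formyl group trans to the tert-alkyl group).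

Step 3
Reactants: 5 (2E)-3-methylpent-2-en-4-yn-1-ol
Product: 6 (2E)-3-methylpenta-2,4-dien-1-ol
Conditions: H2 (1 atm), Pd/CaCO3 poisoned with Pb(OAc)2, quinoline, EtOAc, 23 °C
Reagents that add atoms: none
Why: Lindlar semihydrogenation of the terminal alkyne to the vinyl group; the existing E double bond is not touched.

Step 4
Reactants: 6 (2E)-3-methylpenta-2,4-dien-1-ol
Product: 7 {[(2E)-3-methylpenta-2,4-dien-1-yl]sulfanyl}benzene
Conditions: PhSSPh, Bu3P, THF, 0 → 23 °C
Reagents that add atoms: diphenyl disulfide, c1ccc(SSc2ccccc2)cc1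
Why: Hata sulfenylation (alkoxyphosphonium formation, then SN2 by thiolate at the primary allylic carbon) should give the conjugated dienyl sulfide, which serves as a Lewis-acid-tolerant, later removable handle on C11.

Step 5
Reactants: 4 (2E)-2,4,4-trimethyl-5-oxohex-2-enal; 7 {[(2E)-3-methylpenta-2,4-dien-1-yl]sulfanyl}benzene
Product: 8 (1R,2S,6S)-1,3-dimethyl-6-(2-methyl-3-oxobutan-2-yl)-2-[(phenylsulfanyl)methyl]cyclohex-3-ene-1-carbaldehyde
Conditions: (R)-3,3-diphenyl-1-(2-methylphenyl)tetrahydro-1H,3H-pyrrolo[1,2-c][1,3,2]oxazaborole protonated with HN(SO2CF3)2 (20 mol %), 7 in excess, CH2Cl2, −78 → −20 °C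
Reagents that add atoms: none
Why: The protonated oxazaborolidine binds the formyl oxygen of 4 and lowers the LUMO of the enal, which should then undergo a concerted, asynchronous, suprafacial [4+2] cycloaddition with s-cis diene 7; this is the catalytic enantioselective Diels–Alder reaction of α-substituted enals. Ring B is closed by intermolecular formation of C5–C6 and C9–C10 in one cycloaddition through a six-membered boat-like transition state, with no tether. C10 and C5 are set relative to each other by the E geometry of the dienophile (C1 and C4 end up trans, which is the trans C5-H/C10-CH3 relationship of the later decalin) and absolutely by the catalyst, which shields one face of the s-trans enal so that the diene adds to the α-Si face. C9 should form as the endo epimer (CH2SPh cis to the formyl group); this is of no consequence, because C9 becomes trigonal again in step 10. The step needs regioselectivity (C9 to C10, C6 to C5): the 1-(phenylsulfanylmethyl) substituent directs the substituted diene terminus to the carbonyl-bearing carbon, and the unsubstituted terminus C6 is the only one that fits the neopentyl-type β-carbon C5. The ketone of 4 is not conjugated and should stay inert.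

Step 6
Reactants: 8 Diels–Alder adduct
Product: 10 (5S,9S,10R)-11-(phenylsulfanyl)drima-1,7-dien-3-one, via aldol adduct 9 (not isolated)
Conditions: KOH (cat.), MeOH, 60 °C
Reagents that add atoms: none
Why: Intramolecular aldol condensation (6-(enolexo)-exo-trig; the methyl group is the only enolisable position and the aldehyde cannot enolise) followed by E1cB dehydration should close ring A across the trans-disposed C10 and C5 substituents.

Step 7
Reactants: 10 (5S,9S,10R)-11-(phenylsulfanyl)drima-1,7-dien-3-one
Product: 12 (5S,9S,10R)-11-(phenylsulfanyl)drim-7-en-3-one, via silyl enol ether 11 (not isolated)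
Conditions: [(Ph3P)CuH]6 (cat.), PhMe2SiH, toluene, 23 °C; then 1 M HCl, THF
Reagents that add atoms: none
Why: Copper hydride-catalysed conjugate hydrosilylation (Stryker-type) reduces only the enone C1=C2 bond; the isolated trisubstituted C7=C8 bond and the sulfide should be untouched, and acid hydrolysis of the silyl enol ether gives the ketone.

Step 8
Reactants: 12 (5S,9S,10R)-11-(phenylsulfanyl)drim-7-en-3-one
Product: 13 (3R,5S,9S,10R)-11-(phenylsulfanyl)drim-7-en-3-ol
Conditions: NaBH4, MeOH/THF, 0 °C
Reagents that add atoms: none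
Why: Borohydride reduction of a 4,4-dimethyl-3-ketone in a trans-decalin; axial hydride delivery (the equatorial trajectory is blocked by the axial C4 methyl) should give the equatorial C3 alcohol, cis to the C10 methyl.

Step 9
Reactants: 13 (3R,5S,9S,10R)-11-(phenylsulfanyl)drim-7-en-3-ol
Product: 14 (3R,5S,9S,10R)-11-(phenylsulfanyl)drim-7-en-3-yl acetate
Conditions: Ac2O, pyridine, DMAP (cat.), CH2Cl2, 23 °C
Reagents that add atoms: acetic anhydride, CC(=O)OC(C)=O
Why: DMAP-catalysed acetylation of the hindered secondary alcohol, with retention at C3.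

Step 10
Reactants: 14 (3R,5S,9S,10R)-11-(phenylsulfanyl)drim-7-en-3-yl acetate
Product: 16 (3R,5S,10R)-drima-7,9(11)-dien-3-yl acetate, via sulfoxide 15 (not isolated)
Conditions: H2O2 (1 equiv), (CF3)2CHOH, 23 °C; evaporate; then CaCO3, toluene, 110 °C
Reagents that add atoms: none
Why: Chemoselective sulfide-to-sulfoxide oxidation, then thermal syn-elimination of benzenesulfenic acid; C9–H is the only β-hydrogen, so the exocyclic C9=C11 bond should form and the C9 configuration from step 5 is erased.

Step 11
Reactants: 16 (3R,5S,10R)-drima-7,9(11)-dien-3-yl acetate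
Product: 18 (3R,5S,9R,10R)-11-hydroxydrim-7-en-3-yl acetate, via B-alkyl-9-BBN adduct 17 (not isolated)
Conditions: 9-BBN, THF, 0 → 23 °C; then H2O2, aq. NaOAc, 0 → 23 °C
Reagents that add atoms: hydrogen peroxide, OO
Why: Anti-Markovnikov hydroboration–oxidation of the 1,1-disubstituted exocyclic alkene (the trisubstituted C7=C8 bond is much slower); the axial C10 methyl blocks one face, so hydrogen should add to C9 from the opposite face and C11 ends cis to the C10 methyl.

Step 12
Reactants: 18 (3R,5S,9R,10R)-11-hydroxydrim-7-en-3-yl acetate; 19 umbelliferone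
Product: 20 (3R,5S,9R,10R)-11-[(2-oxo-2H-chromen-7-yl)oxy]drim-7-en-3-yl acetate (CNP0224712.1)
Conditions: PPh3, DIAD, THF, 0 → 40 °C
Reagents that add atoms: none
Why: Mitsunobu etherification of the primary alcohol with the acidic phenol; no stereocentre is involved and the acetate and lactone should be inert.

**Compound list**

1 | 4-hydroxy-3,3-dimethylbutan-2-one | CC(=O)C(C)(C)CO | starting material
2 | 2,2-dimethyl-3-oxobutanal | CC(=O)C(C)(C)C=O | intermediate
3 | 2-(triphenyl-λ5-phosphanylidene)propanal | CC(C=O)=P(c1ccccc1)(c1ccccc1)c1ccccc1 | starting material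
4 | (2E)-2,4,4-trimethyl-5-oxohex-2-enal | CC(=O)C(C)(C)/C=C(\C)C=O | intermediate
5 | (2E)-3-methylpent-2-en-4-yn-1-ol | C#C/C(C)=C/CO | starting material
6 | (2E)-3-methylpenta-2,4-dien-1-ol | C=C/C(C)=C/CO | intermediate
7 | {[(2E)-3-methylpenta-2,4-dien-1-yl]sulfanyl}benzene | C=C/C(C)=C/CSc1ccccc1 | intermediate
8 | (1R,2S,6S)-1,3-dimethyl-6-(2-methyl-3-oxobutan-2-yl)-2-[(phenylsulfanyl)methyl]cyclohex-3-ene-1-carbaldehyde | O=C[C@@]1(C)[C@@H](CSc2ccccc2)C(C)=CC[C@@H]1C(C)(C)C(C)=O | intermediate
9 | 1-hydroxy-11-(phenylsulfanyl)drim-7-en-3-one, aldol adduct (C5, C9, C10 as in 10; both C1 epimers) | O=C1CC(O)[C@@]2(C)[C@@H](CSc3ccccc3)C(C)=CC[C@@H]2C1(C)C | intermediate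
10 | (5S,9S,10R)-11-(phenylsulfanyl)drima-1,7-dien-3-one | O=C1C=C[C@@]2(C)[C@@H](CSc3ccccc3)C(C)=CC[C@@H]2C1(C)C | intermediate
11 | (5S,9S,10R)-3-[(dimethylphenylsilyl)oxy]-11-(phenylsulfanyl)drima-2,7-diene | C[Si](C)(c1ccccc1)OC1=CC[C@@]2(C)[C@@H](CSc3ccccc3)C(C)=CC[C@@H]2C1(C)C | intermediate
12 | (5S,9S,10R)-11-(phenylsulfanyl)drim-7-en-3-one | O=C1CC[C@@]2(C)[C@@H](CSc3ccccc3)C(C)=CC[C@@H]2C1(C)C | intermediate
13 | (3R,5S,9S,10R)-11-(phenylsulfanyl)drim-7-en-3-ol | O[C@@H]1CC[C@@]2(C)[C@@H](CSc3ccccc3)C(C)=CC[C@@H]2C1(C)C | intermediate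
14 | (3R,5S,9S,10R)-11-(phenylsulfanyl)drim-7-en-3-yl acetate | CC(=O)O[C@@H]1CC[C@@]2(C)[C@@H](CSc3ccccc3)C(C)=CC[C@@H]2C1(C)C | intermediate
15 | (3R,5S,9S,10R)-11-(phenylsulfinyl)drim-7-en-3-yl acetate (both configurations at sulfur) | CC(=O)O[C@@H]1CC[C@@]2(C)[C@@H](CS(=O)c3ccccc3)C(C)=CC[C@@H]2C1(C)C | intermediate
16 | (3R,5S,10R)-drima-7,9(11)-dien-3-yl acetate | CC(=O)O[C@@H]1CC[C@@]2(C)C(=C)C(C)=CC[C@@H]2C1(C)C | intermediate
17 | B-alkyl-9-borabicyclo[3.3.1]nonane adduct of 16 (boron on C11; ring configuration as in 18) | CC(=O)O[C@@H]1CC[C@@]2(C)[C@H](CB3C4CCCC3CCC4)C(C)=CC[C@@H]2C1(C)C | intermediate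
18 | (3R,5S,9R,10R)-11-hydroxydrim-7-en-3-yl acetate | CC(=O)O[C@@H]1CC[C@@]2(C)[C@H](CO)C(C)=CC[C@@H]2C1(C)C | intermediate
19 | umbelliferone (7-hydroxy-2H-chromen-2-one) | Oc1ccc2ccc(=O)oc2c1 | starting material
20 | (3R,5S,9R,10R)-11-[(2-oxo-2H-chromen-7-yl)oxy]drim-7-en-3-yl acetate | CC(=O)O[C@@H]1CC[C@@]2(C)[C@H](COc3ccc4ccc(=O)oc4c3)C(C)=CC[C@@H]2C1(C)C | target

**Step count.** Total: 12 steps. Longest linear sequence: 10 steps (steps 1, 2 and 5–12).

**Steps most likely to fail**

Step 5. What may go wrong: the hindered α,β-disubstituted enal may react too slowly, so that diene decomposition, an uncatalysed background reaction or catalyst binding to the ketone erodes conversion and enantioselectivity. Fallback: the enal is activated as a chiral vinyl oxocarbenium ion (auxiliary-controlled ionic Diels–Alder reaction). Setting out from 4, acetalisation with one antipode of anti-pentane-2,4-diol (PPTS, benzene, reflux with water removal) would give the dioxane acetal of 4, F1. Ionisation with TiCl4/Ti(OiPr)4 in CH2Cl2 at −78 °C in the presence of 7 would give the cycloadduct acetal, F2, with the face controlled by the auxiliary. Aqueous acid hydrolysis comes back to the route at 8. The diol antipode is chosen to match the required facial sense.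

Step 11. What may go wrong: the borane may add to the wrong face of the exocyclic double bond, or attack the conjugated diene unselectively. Fallback: C9 is set by kinetic protonation of a dienolate instead. Setting out from sulfoxide 15 (isolated after the oxidation of step 10), Pummerer rearrangement (trifluoroacetic anhydride, 2,6-lutidine, CH2Cl2, 0 °C) would give the α-trifluoroacetoxy sulfide, F3. Hydrolysis with aqueous NaHCO3 would give the 9-epi aldehyde, F4. Et3N/Me3SiOTf would convert it to the trimethylsilyl dienol ether, F5. Desilylation with Bu4NF buffered with AcOH (THF, −78 °C) should protonate C9 from the face opposite the C10 methyl and give the aldehyde with the required C9 configuration, F6. NaBH4 (MeOH, −20 °C) comes back to the route at 18.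

Step 12. What may go wrong: SN2 displacement at the β-branched C11 next to the quaternary C10 may be slow, with competing elimination back towards the diene. Fallback: the ether bond is made at the aryl carbon instead. Setting out from 18, palladium-catalysed C–O cross-coupling with commercial 7-bromo-2H-chromen-2-one (Pd(OAc)2, a bulky biaryl di-tert-butylphosphine ligand, Cs2CO3, toluene, 80 °C) would come back to the route directly at 20; no compound outside the list is made (F0).

**Further compounds**

F1 | step 5 | (2E)-3,3-dimethyl-5-(trans-4,6-dimethyl-1,3-dioxan-2-yl)hex-4-en-2-one (acetal of 4; the diol unit, a single enantiomer, is drawn without its configuration here and in F2) | CC(=O)C(C)(C)/C=C(\C)C1OC(C)CC(C)O1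
F2 | step 5 | trans-4,6-dimethyl-1,3-dioxane acetal of aldehyde 8 | CC1CC(C)OC(O1)[C@@]2(C)[C@@H](CSc3ccccc3)C(C)=CC[C@@H]2C(C)(C)C(C)=O
F3 | step 11 | (3R,5S,9S,10R)-11-(phenylsulfanyl)-11-(trifluoroacetoxy)drim-7-en-3-yl acetate (C11 epimers) | CC(=O)O[C@@H]1CC[C@@]2(C)[C@@H](C(OC(=O)C(F)(F)F)Sc3ccccc3)C(C)=CC[C@@H]2C1(C)C
F4 | step 11 | (3R,5S,9S,10R)-11-oxodrim-7-en-3-yl acetate (9-epi aldehyde) | CC(=O)O[C@@H]1CC[C@@]2(C)[C@@H](C=O)C(C)=CC[C@@H]2C1(C)C
F5 | step 11 | (3R,5S,10R)-11-[(trimethylsilyl)oxy]drima-7,9(11)-dien-3-yl acetate (enol ether E/Z mixture) | CC(=O)O[C@@H]1CC[C@@]2(C)C(=CO[Si](C)(C)C)C(C)=CC[C@@H]2C1(C)C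
F6 | step 11 | (3R,5S,9R,10R)-11-oxodrim-7-en-3-yl acetate | CC(=O)O[C@@H]1CC[C@@]2(C)[C@H](C=O)C(C)=CC[C@@H]2C1(C)C
F0 | step 12 | none | none
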